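In a closed, stirred flask the solid substrate lies undissolved beside a solution of reagent and free catalyst, and the target is counted against the solid charged.

| flask | solid substrate | reagent | free catalyst | temperature | remark | time |
|---|---|---|---|---|---|---|
| delta | 0.10 M | 2 equiv | 1.4 mol% | 18 °C | run made earlier |  |
| beta | 0.10 M | 2 equiv | 2.2 mol% | 34 °C | run made earlier |  |
| teal | 0.10 M | 2.00 equiv | 1 mol% | 25 °C |  | 2.0 min |
| red | 0.10 M | 2.00 equiv | 1 mol% | 40 °C |  | 2.0 min |
| violet | 0.10 M | 2.00 equiv | 1 mol% |  | at 40 °C until 25 s, from then on at 10 °C | 2.0 min |
| grey | 0.10 M | 2.00 equiv | 1 mol% | 10 °C |  | 2.0 min |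

| run | time / s | target / % |
|---|---|---|
| delta | 10.0 | 1.9 |
| delta | 25.0 | 6.5 |
| delta | 40.0 | 10.5 |
| delta | 60.0 | 15.1 |
| delta | 90.0 | 23.1 |
| beta | 12.0 | 9.1 |
| beta | 25.0 | 18.6 |
| beta | 40.0 | 29.1 |
| beta | 50.0 | 39.4 |
| beta | 60.0 | 44.6 |

(readings scatter by 1 percentage point)

1. the flask with the highest amount of target, in percent of the solid substrate charged ("all alike" if they lie within 1.5 percentage points) (teal / red / violet / grey / all alike)
2. final target, as a percentage of the solid substrate charged, in teal
3. final target, as a percentage of the solid substrate charged, in red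
4. final target, as a percentage of the solid substrate charged, in violet
5. final target, as a percentage of the solid substrate charged, in grey

- solid substrate is a solid; its amount is given per volume of the solution
- at the start none of the solid substrate is in solution
- what has only dissolved of solid substrate counts as not reacted

Within the scatter, both earlier runs rise as straight lines through the origin, which looks zero-order in the solid. So we reckon with the fraction left, which falls linearly as 1 − t/τ. Taking first order in free catalyst and scaling to 1 mol%, the last readings give 9.09 min at 18 °C and 4.93 min at 34 °C. Each is the time the straight line at that loading needs for the whole charge, the emptying time τ.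

Now the curve for a flask at 1 mol%. It leaves the origin with slope 1/τ and has its knee at t = τ, where the straight line meets the full charge. Beyond the knee lies the level of the full charge, since at 2.00 equiv the solid substrate is the limiting reagent if one reagent goes per target. At 34 °C the line stands at 40.5 % after 2.0 min, and at 18 °C at 22.0 %.

Between those temperatures τ fell by a factor 1.84, whereas red's knee would need a further factor 2.46 from 34 °C to 40 °C, so we expect teal, red, violet and grey each to stop on its line before the knee. Red, hotter than beta, should stand above 40.5 %. Teal should lie between 22.0 % and 40.5 %, and grey, colder than delta, below 22.0 %. On such straight lines, while solid remains, the fractions used add stretch by stretch as time over τ, so violet, with 25 s at red's τ and the rest at grey's, should land between grey and red.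

The forecast names red, with teal 29 %, red 51 % (range 43 % to 85 %), violet 24 % and grey 16 %. Its ground: “I assume first order in free catalyst”.

The flask with the most target is red, at 66.5 %, with teal 35.2 %, violet 24.9 % and grey 13.1 %.

    solid substrate ⇌ starting material, rate k1*(cs1 - [starting material]) while solid is left; crystals form when [starting material] > cs1 (solubility = 5.50 mM, k = 0.288 s⁻¹)
    catalyst intermediate A → catalyst intermediate B (k = 15.3 s⁻¹, Ea = 67.0 kJ mol⁻¹)
    catalyst intermediate C → catalyst intermediate D (k = 5.39 s⁻¹, Ea = 69.0 kJ mol⁻¹)
    starting material + free catalyst ⇌ catalyst intermediate A (K = 326 L mol⁻¹, k = 91.0 L mol⁻¹ s⁻¹, Ea = 50.0 kJ mol⁻¹, ΔH = −34.0 kJ mol⁻¹)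
    catalyst intermediate D ⇌ free catalyst + target (K = 0.230 M, k = 10.9 s⁻¹, Ea = 61.0 kJ mol⁻¹, ΔH = −36.0 kJ mol⁻¹)
    reagent + catalyst intermediate B ⇌ catalyst intermediate C (K = 6.66 L mol⁻¹, k = 51.6 L mol⁻¹ s⁻¹, Ea = 39.0 kJ mol⁻¹, ΔH = 5.00 kJ mol⁻¹)
    (constants at 25 °C)

In red, solid substrate still stands at 29.3 % of the charge after 2.00 min, and the emptying time read from red's final target, 3.01 min, is shorter than the 4.93 min read for 34 °C. Grey read the same way gives 15.3 min, and the two stretches of violet, reckoned with these two times, add to 24.2 %, against 24.9 % in violet. Teal's emptying time, 5.68 min, puts 0.7 of the charge at 3.98 min, and teal reaches that conversion at 4.12 min.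

All runs are simulated with made-up constants; scatter was added.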